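## Retrosynthetic overview

1. The target comes from fluoride removal of five silyl groups; the enone is made last by aldol addition and dehydration of the C8 acetyl group with a protected 4-hydroxybenzaldehyde.
2. The pyran ring of the chroman is closed at C2–O by a Mitsunobu reaction (inversion) of an (S)-benzylic alcohol from asymmetric transfer hydrogenation; the aryl ketone comes from a Weinreb amide and an aryl Grignard reagent.
3. The Weinreb amide comes from aminolysis of an 8-acetyl-3,4-dihydrocoumarin. That lactone is made in one step (C4a–C4 bond, C4 stereocentre, lactone ring) by the proposed carbene-catalysed oxidative annulation of a protected 2,4-dihydroxy-6-methoxyacetophenone with a δ-silyloxy enal.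
4. The enal comes from cross-metathesis of a homoallylic silyl ether; its carbinol centre is set by Keck allylation of a 3-arylpropanal.
5. Ring order: the benzene rings are bought; the lactone ring is formed first and then opened; the pyran ring of the chroman is closed last.

Abbreviations: TBS = tert-butyldimethylsilyl, TIPS = triisopropylsilyl.

Assumption: the catalysts of steps 4 and 10 are taken to follow their usual facial models; if a model run shows the opposite sense, the mirror-image catalyst is used with no other change. In step 7, the catalyst enantiomer that furnishes (4S)-9 in a model run is the one used.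

Note on descriptors: the carbon that becomes C4 of the chroman never changes geometry after step 7. Its label reads S in 9, 10, 13 and 20 but R in 14, 15, 17, 18 and 19, only because the silyloxy-bearing arm outranks the other arm there.

## Route

Step 1
Reactants: 1 1-(2,4-dihydroxy-6-methoxyphenyl)ethan-1-one
Product: 2 1-[2-hydroxy-6-methoxy-4-(TIPS-oxy)phenyl]ethan-1-one
Conditions: TIPSCl (1.05 equiv), imidazole, CH2Cl2, 0 → 25 °C
Reagents that add atoms: triisopropylsilyl chloride, CC(C)[Si](Cl)(C(C)C)C(C)C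
Why: Phenol silylation; the 4-OH is the only phenol not held in a hydrogen bond to the acetyl carbonyl, so it reacts selectively and the chelated 2-OH stays free for step 7.

Step 2
Reactants: 3 methyl 3-(4-hydroxyphenyl)propanoate
Product: 4 methyl 3-[4-(TBS-oxy)phenyl]propanoate
Conditions: TBSCl, imidazole, DMF, 25 °C
Reagents that add atoms: tert-butyldimethylsilyl chloride, CC(C)(C)[Si](C)(C)Cl
Why: Standard phenol silylation; the aryl TBS ether survives the later organometallic and redox steps and is removed by fluoride at the end.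

Step 3
Reactants: 4 methyl 3-[4-(TBS-oxy)phenyl]propanoate
Product: 5 3-[4-(TBS-oxy)phenyl]propanal
Conditions: i-Bu2AlH (1.05 equiv), CH2Cl2, −78 °C; MeOH, then aq. potassium sodium tartrate
Reagents that add atoms: none
Why: Partial ester reduction; at −78 °C the aluminium hemiacetal is stable until work-up, so reduction stops at the aldehyde.

Step 4
Reactants: 5 3-[4-(TBS-oxy)phenyl]propanal
Product: 6 (3R)-1-[4-(TBS-oxy)phenyl]hex-5-en-3-ol
Conditions: allylSnBu3 (1.5 equiv), Ti(OiPr)4 (10 mol%), (S)-BINOL (20 mol%), 4 Å molecular sieves, CH2Cl2, −20 °C, 60 h; aq. NaHCO3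
Reagents that add atoms: allyltributylstannane, C=CC[Sn](CCCC)(CCCC)CCCC
Why: Keck asymmetric allylation; the (S)-BINOL titanium Lewis acid directs allyl transfer to the Si face of the aldehyde, which for this unbranched aldehyde gives the (R)-alcohol that becomes the side-chain carbinol of the target.

Step 5
Reactants: 6 (3R)-1-[4-(TBS-oxy)phenyl]hex-5-en-3-ol
Product: 7 (3R)-3-(TBS-oxy)-1-[4-(TBS-oxy)phenyl]hex-5-ene
Conditions: TBSCl, imidazole, DMF, 25 °C
Reagents that add atoms: tert-butyldimethylsilyl chloride, CC(C)(C)[Si](C)(C)Cl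
Why: Silyl ether formation; the secondary TBS ether blocks translactonisation and hemiketal formation in steps 7 to 10 and leaves the stereocentre untouched.

Step 6
Reactants: 7 (3R)-3-(TBS-oxy)-1-[4-(TBS-oxy)phenyl]hex-5-ene
Product: 8 (2E,5R)-5-(TBS-oxy)-7-[4-(TBS-oxy)phenyl]hept-2-enal
Conditions: crotonaldehyde (5 equiv), second-generation Hoveyda–Grubbs catalyst RuCl2(H2IMes)(=CH-C6H4-2-OiPr) (5 mol%), CH2Cl2, 40 °C
Reagents that add atoms: (E)-crotonaldehyde, C/C=C/C=O
Why: Olefin cross-metathesis of a terminal alkene with an electron-poor partner gives the thermodynamically favoured (E)-enal with loss of propene and does not touch the stereocentre.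

Step 7
Reactants: 2 1-[2-hydroxy-6-methoxy-4-(TIPS-oxy)phenyl]ethan-1-one; 8 (2E,5R)-5-(TBS-oxy)-7-[4-(TBS-oxy)phenyl]hept-2-enal
Product: 9 (4S)-8-acetyl-4-{(2R)-2-(TBS-oxy)-4-[4-(TBS-oxy)phenyl]butyl}-7-methoxy-5-(TIPS-oxy)chroman-2-one
Conditions: cis-2-mesityl-5a,10b-dihydro-4H,6H-indeno[2,1-b][1,2,4]triazolo[4,3-d][1,4]oxazin-2-ium chloride (10 mol%) of the appropriate handedness, i-Pr2NEt (1.2 equiv), LiCl (1.0 equiv), 3,3′,5,5′-tetra-tert-butyl-4,4′-diphenoquinone (1.2 equiv), THF/toluene 1:1, 25 °C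
Reagents that add atoms: none
Why: Proposed new method: the triazolylidene carbene adds to enal 8 and the diphenoquinone oxidises the catalyst-bound adduct to an α,β-unsaturated acyl azolium; the lithium-chelated phenoxide of 2 then adds to the acyl carbon and a Coates–Claisen-type [3,3] shift (or the equivalent ortho conjugate addition) joins the only free ortho carbon of 2 to the β-carbon on the face left open by the indane wall of the catalyst, which sets C4 as S under catalyst control whatever the remote silyloxy centre, and lactonisation by the same oxygen releases the carbene; the closest known reaction type is the oxidative carbene-catalysed [3+3] annulation of enals with 1,3-dicarbonyls, kojic acids and 2-naphthols, which has not been shown for a monocyclic hydrogen-bonded o-acylphenol.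

Step 8
Reactants: 9 (4S)-8-acetyl-4-{(2R)-2-(TBS-oxy)-4-[4-(TBS-oxy)phenyl]butyl}-7-methoxy-5-(TIPS-oxy)chroman-2-one
Product: 10 (3S,5R)-3-[3-acetyl-2-hydroxy-4-methoxy-6-(TIPS-oxy)phenyl]-5-(TBS-oxy)-7-[4-(TBS-oxy)phenyl]-N-methoxy-N-methylheptanamide
Conditions: MeNH(OMe)·HCl (3 equiv), i-PrMgCl (6 equiv), THF, −20 °C; then 9, −20 → 0 °C; aq. NH4Cl
Reagents that add atoms: N,O-dimethylhydroxylamine hydrochloride, CNOC.Cl
Why: Weinreb amide formation by aminolysis; the chloromagnesium amide opens the activated aryl lactone much faster than it reacts at the hindered, hydrogen-bonded acetyl group, and no stereocentre is touched.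

Step 9
Reactants: 10 (3S,5R)-3-[3-acetyl-2-hydroxy-4-methoxy-6-(TIPS-oxy)phenyl]-5-(TBS-oxy)-7-[4-(TBS-oxy)phenyl]-N-methoxy-N-methylheptanamide; 11 (4-bromophenoxy)(tert-butyl)dimethylsilane
Product: 13 (3S,5R)-3-[3-acetyl-2-hydroxy-4-methoxy-6-(TIPS-oxy)phenyl]-5-(TBS-oxy)-1,7-bis[4-(TBS-oxy)phenyl]heptan-1-one, via aryl Grignard reagent 12 (not isolated)
Conditions: 11, Mg, THF, 40 °C (gives 12); 10, 12 (3 equiv), THF, −20 → 0 °C; aq. NH4Cl
Reagents that add atoms: none
Why: Weinreb ketone synthesis; the Grignard reagent adds once to the amide through the stable magnesium chelate, while the acetyl group, flanked by two ortho substituents and conjugated to the magnesium phenoxide formed by the first equivalent, does not add.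

Step 10
Reactants: 13 (3S,5R)-3-[3-acetyl-2-hydroxy-4-methoxy-6-(TIPS-oxy)phenyl]-5-(TBS-oxy)-1,7-bis[4-(TBS-oxy)phenyl]heptan-1-one
Product: 14 (1S,3R,5R)-3-[3-acetyl-2-hydroxy-4-methoxy-6-(TIPS-oxy)phenyl]-5-(TBS-oxy)-1,7-bis[4-(TBS-oxy)phenyl]heptan-1-ol
Conditions: RuCl[(S,S)-TsDPEN](p-cymene) (2 mol%), HCO2H/Et3N 5:2, EtOAc, 40 °C
Reagents that add atoms: none
Why: Noyori–Ikariya asymmetric transfer hydrogenation; the (S,S)-TsDPEN ruthenium hydride reduces the unhindered aryl alkyl ketone to the (1S)-alcohol under catalyst control, while the di-ortho-substituted, hydrogen-bonded acetyl group is too hindered to react.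

Step 11
Reactants: 14 (1S,3R,5R)-3-[3-acetyl-2-hydroxy-4-methoxy-6-(TIPS-oxy)phenyl]-5-(TBS-oxy)-1,7-bis[4-(TBS-oxy)phenyl]heptan-1-ol
Product: 15 1-[(2R,4R)-4-{(2R)-2-(TBS-oxy)-4-[4-(TBS-oxy)phenyl]butyl}-2-[4-(TBS-oxy)phenyl]-7-methoxy-5-(TIPS-oxy)chroman-8-yl]ethan-1-one (2,4-trans)
Conditions: PPh3 (1.5 equiv), DIAD (1.5 equiv), toluene, −20 → 0 °C
Reagents that add atoms: none
Why: Mitsunobu etherification; the phenol displaces the benzylic oxyphosphonium in a six-membered SN2 ring closure with inversion, which turns the (1S)-carbinol into C2 (R) and gives the 2,4-trans chroman.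

Step 12
Reactants: 15 1-[(2R,4R)-4-{(2R)-2-(TBS-oxy)-4-[4-(TBS-oxy)phenyl]butyl}-2-[4-(TBS-oxy)phenyl]-7-methoxy-5-(TIPS-oxy)chroman-8-yl]ethan-1-one; 16 4-(TBS-oxy)benzaldehyde
Product: 17 3-hydroxy-1-[(2R,4R)-4-{(2R)-2-(TBS-oxy)-4-[4-(TBS-oxy)phenyl]butyl}-2-[4-(TBS-oxy)phenyl]-7-methoxy-5-(TIPS-oxy)chroman-8-yl]-3-[4-(TBS-oxy)phenyl]propan-1-one (both carbinol epimers)
Conditions: LiN(SiMe3)2 (1.2 equiv), THF, −78 °C; 16 (1.5 equiv), −78 °C; AcOH, −78 °C
Reagents that add atoms: none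
Why: Directed aldol addition; the kinetic lithium enolate of the methyl ketone adds to the non-enolisable aldehyde and a cold acidic quench prevents retro-aldol, while the new carbinol centre is left uncontrolled because step 13 destroys it.

Step 13
Reactants: 17 3-hydroxy-1-[(2R,4R)-4-{(2R)-2-(TBS-oxy)-4-[4-(TBS-oxy)phenyl]butyl}-2-[4-(TBS-oxy)phenyl]-7-methoxy-5-(TIPS-oxy)chroman-8-yl]-3-[4-(TBS-oxy)phenyl]propan-1-one
Product: 19 (2E)-1-[(2R,4R)-4-{(2R)-2-(TBS-oxy)-4-[4-(TBS-oxy)phenyl]butyl}-2-[4-(TBS-oxy)phenyl]-7-methoxy-5-(TIPS-oxy)chroman-8-yl]-3-[4-(TBS-oxy)phenyl]prop-2-en-1-one, via mesylate 18 (not isolated)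
Conditions: MsCl (2 equiv), Et3N (5 equiv), CH2Cl2, 0 → 25 °C
Reagents that add atoms: none
Why: Mesylation followed by E1cB elimination gives the conjugated (E)-enone as the thermodynamically favoured chalcone geometry.

Step 14
Reactants: 19 (2E)-1-[(2R,4R)-4-{(2R)-2-(TBS-oxy)-4-[4-(TBS-oxy)phenyl]butyl}-2-[4-(TBS-oxy)phenyl]-7-methoxy-5-(TIPS-oxy)chroman-8-yl]-3-[4-(TBS-oxy)phenyl]prop-2-en-1-one
Product: 20 (2E)-1-[(2R,4S)-5-hydroxy-4-[(2R)-2-hydroxy-4-(4-hydroxyphenyl)butyl]-2-(4-hydroxyphenyl)-7-methoxychroman-8-yl]-3-(4-hydroxyphenyl)prop-2-en-1-one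
Conditions: Bu4NF (8 equiv), AcOH (8 equiv), THF, 0 → 25 °C
Reagents that add atoms: none
Why: Fluoride desilylation buffered with acetic acid removes the four TBS groups and the TIPS group without base-induced quinone-methide opening of the p-hydroxybenzyl ether at C2 or addition to the enone, and no bond at a stereocentre is touched.

## Compound list

1 | 1-(2,4-dihydroxy-6-methoxyphenyl)ethan-1-one | COc1cc(O)cc(O)c1C(C)=O | starting material
2 | 1-[2-hydroxy-6-methoxy-4-(TIPS-oxy)phenyl]ethan-1-one | COc1cc(O[Si](C(C)C)(C(C)C)C(C)C)cc(O)c1C(C)=O | intermediate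
3 | methyl 3-(4-hydroxyphenyl)propanoate | COC(=O)CCc1ccc(O)cc1 | starting material
4 | methyl 3-[4-(TBS-oxy)phenyl]propanoate | COC(=O)CCc1ccc(O[Si](C)(C)C(C)(C)C)cc1 | intermediate
5 | 3-[4-(TBS-oxy)phenyl]propanal | O=CCCc1ccc(O[Si](C)(C)C(C)(C)C)cc1 | intermediate
6 | (3R)-1-[4-(TBS-oxy)phenyl]hex-5-en-3-ol | C=CC[C@H](O)CCc1ccc(O[Si](C)(C)C(C)(C)C)cc1 | intermediate
7 | (3R)-3-(TBS-oxy)-1-[4-(TBS-oxy)phenyl]hex-5-ene | C=CC[C@H](O[Si](C)(C)C(C)(C)C)CCc1ccc(O[Si](C)(C)C(C)(C)C)cc1 | intermediate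
8 | (2E,5R)-5-(TBS-oxy)-7-[4-(TBS-oxy)phenyl]hept-2-enal | O=C/C=C/C[C@H](O[Si](C)(C)C(C)(C)C)CCc1ccc(O[Si](C)(C)C(C)(C)C)cc1 | intermediate
9 | (4S)-8-acetyl-4-{(2R)-2-(TBS-oxy)-4-[4-(TBS-oxy)phenyl]butyl}-7-methoxy-5-(TIPS-oxy)chroman-2-one | COc1cc(O[Si](C(C)C)(C(C)C)C(C)C)c2c(c1C(C)=O)OC(=O)C[C@@H]2C[C@H](O[Si](C)(C)C(C)(C)C)CCc1ccc(O[Si](C)(C)C(C)(C)C)cc1 | intermediate
10 | (3S,5R)-3-[3-acetyl-2-hydroxy-4-methoxy-6-(TIPS-oxy)phenyl]-5-(TBS-oxy)-7-[4-(TBS-oxy)phenyl]-N-methoxy-N-methylheptanamide | COc1cc(O[Si](C(C)C)(C(C)C)C(C)C)c(c(O)c1C(C)=O)[C@H](CC(=O)N(C)OC)C[C@H](O[Si](C)(C)C(C)(C)C)CCc1ccc(O[Si](C)(C)C(C)(C)C)cc1 | intermediate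
11 | (4-bromophenoxy)(tert-butyl)dimethylsilane | CC(C)(C)[Si](C)(C)Oc1ccc(Br)cc1 | starting material
12 | [4-(TBS-oxy)phenyl]magnesium bromide | CC(C)(C)[Si](C)(C)Oc1ccc([Mg]Br)cc1 | intermediate
13 | (3S,5R)-3-[3-acetyl-2-hydroxy-4-methoxy-6-(TIPS-oxy)phenyl]-5-(TBS-oxy)-1,7-bis[4-(TBS-oxy)phenyl]heptan-1-one | COc1cc(O[Si](C(C)C)(C(C)C)C(C)C)c(c(O)c1C(C)=O)[C@H](CC(=O)c1ccc(O[Si](C)(C)C(C)(C)C)cc1)C[C@H](O[Si](C)(C)C(C)(C)C)CCc1ccc(O[Si](C)(C)C(C)(C)C)cc1 | intermediate
14 | (1S,3R,5R)-3-[3-acetyl-2-hydroxy-4-methoxy-6-(TIPS-oxy)phenyl]-5-(TBS-oxy)-1,7-bis[4-(TBS-oxy)phenyl]heptan-1-ol | COc1cc(O[Si](C(C)C)(C(C)C)C(C)C)c(c(O)c1C(C)=O)[C@H](C[C@H](O)c1ccc(O[Si](C)(C)C(C)(C)C)cc1)C[C@H](O[Si](C)(C)C(C)(C)C)CCc1ccc(O[Si](C)(C)C(C)(C)C)cc1 | intermediate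
15 | 1-[(2R,4R)-4-{(2R)-2-(TBS-oxy)-4-[4-(TBS-oxy)phenyl]butyl}-2-[4-(TBS-oxy)phenyl]-7-methoxy-5-(TIPS-oxy)chroman-8-yl]ethan-1-one | COc1cc(O[Si](C(C)C)(C(C)C)C(C)C)c2c(c1C(C)=O)O[C@@H](c1ccc(O[Si](C)(C)C(C)(C)C)cc1)C[C@@H]2C[C@H](O[Si](C)(C)C(C)(C)C)CCc1ccc(O[Si](C)(C)C(C)(C)C)cc1 | intermediate
16 | 4-(TBS-oxy)benzaldehyde | CC(C)(C)[Si](C)(C)Oc1ccc(C=O)cc1 | starting material
17 | 3-hydroxy-1-[(2R,4R)-4-{(2R)-2-(TBS-oxy)-4-[4-(TBS-oxy)phenyl]butyl}-2-[4-(TBS-oxy)phenyl]-7-methoxy-5-(TIPS-oxy)chroman-8-yl]-3-[4-(TBS-oxy)phenyl]propan-1-one (both carbinol epimers) | COc1cc(O[Si](C(C)C)(C(C)C)C(C)C)c2c(c1C(=O)CC(O)c1ccc(O[Si](C)(C)C(C)(C)C)cc1)O[C@@H](c1ccc(O[Si](C)(C)C(C)(C)C)cc1)C[C@@H]2C[C@H](O[Si](C)(C)C(C)(C)C)CCc1ccc(O[Si](C)(C)C(C)(C)C)cc1 | intermediate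
18 | methanesulfonate of 17 at the new carbinol (both epimers) | COc1cc(O[Si](C(C)C)(C(C)C)C(C)C)c2c(c1C(=O)CC(OS(C)(=O)=O)c1ccc(O[Si](C)(C)C(C)(C)C)cc1)O[C@@H](c1ccc(O[Si](C)(C)C(C)(C)C)cc1)C[C@@H]2C[C@H](O[Si](C)(C)C(C)(C)C)CCc1ccc(O[Si](C)(C)C(C)(C)C)cc1 | intermediate
19 | (2E)-1-[(2R,4R)-4-{(2R)-2-(TBS-oxy)-4-[4-(TBS-oxy)phenyl]butyl}-2-[4-(TBS-oxy)phenyl]-7-methoxy-5-(TIPS-oxy)chroman-8-yl]-3-[4-(TBS-oxy)phenyl]prop-2-en-1-one | COc1cc(O[Si](C(C)C)(C(C)C)C(C)C)c2c(c1C(=O)/C=C/c1ccc(O[Si](C)(C)C(C)(C)C)cc1)O[C@@H](c1ccc(O[Si](C)(C)C(C)(C)C)cc1)C[C@@H]2C[C@H](O[Si](C)(C)C(C)(C)C)CCc1ccc(O[Si](C)(C)C(C)(C)C)cc1 | intermediate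
20 | (2E)-1-[(2R,4S)-5-hydroxy-4-[(2R)-2-hydroxy-4-(4-hydroxyphenyl)butyl]-2-(4-hydroxyphenyl)-7-methoxychroman-8-yl]-3-(4-hydroxyphenyl)prop-2-en-1-one | COc1cc(O)c2c(c1C(=O)/C=C/c1ccc(O)cc1)O[C@@H](c1ccc(O)cc1)C[C@@H]2C[C@H](O)CCc1ccc(O)cc1 | target

## Summary

Total step count: 14.
Longest linear sequence: 13 steps (3 to 20, steps 2 to 14).

Three steps most likely to fail:

**Step 7 (proposed new annulation).** The phenol of 2 is hydrogen-bonded and carries an acyl group, so C-attack may be slow. Other risks are attack at the para carbon, γ-deprotonation of the acyl azolium with loss of silanol, and base-induced O-to-C acyl shift of the o-acyloxy acetophenone product. Fallback with known chemistry: set out from phenol 2 and enal 8 under iminium catalysis with (R)-α,α-diphenylprolinol trimethylsilyl ether (20 mol%) and benzoic acid in toluene at 0 °C. Friedel–Crafts-type conjugate addition and hemiacetal closure give the 8-acetylchroman-2-ol lactol F1, with C4 set by the shielding of the catalyst. Oxidation of the lactol with pyridinium chlorochromate [C5H5NH][CrO3Cl] in CH2Cl2 gives lactone 9, where the route is rejoined.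

**Step 9 (Grignard addition beside a free acetyl group).** Enolisation of, or addition to, the acetyl ketone and over-addition would cut the yield. Fallback: set out from lactone 9 and open it with AlMe3/EtSH in CH2Cl2 at 0 °C to the S-ethyl thioester F2. Grignard reagent 12 is transmetalated with ZnCl2 to [4-(TBS-oxy)phenyl]zinc chloride F3. Fukuyama coupling of the two with PdCl2(PPh3)2 (5 mol%) in toluene/THF at 25 °C gives ketone 13, where the route is rejoined; organozinc reagents do not add to the acetyl group.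

**Step 11 (Mitsunobu closure).** The silyloxyphenyl group stabilises a benzylic cation, so part of the reaction may leak through SN1 or eliminate to the styrene, which erodes the configuration at C2. Fallback: set out from diol 14 (or from any C1-epimeric mixture) and treat it with 10-camphorsulfonic acid (10 mol%) in CH2Cl2 at 0 °C. This is a stereoconvergent SN1 cyclodehydration under thermodynamic control. The bulky C5 silyloxy group forces the C4 chain pseudo-axial and the C2 aryl group then sits equatorial, which is the 2,4-trans isomer; the cis epimer re-ionises and funnels to it. The route is rejoined at chroman 15, and no new compound is made: none F0.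

## Further compounds

F1 | step 7 | 1-[(4S)-4-{(2R)-2-(TBS-oxy)-4-[4-(TBS-oxy)phenyl]butyl}-2-hydroxy-7-methoxy-5-(TIPS-oxy)chroman-8-yl]ethan-1-one (lactol, both anomers) | COc1cc(O[Si](C(C)C)(C(C)C)C(C)C)c2c(c1C(C)=O)OC(O)C[C@@H]2C[C@H](O[Si](C)(C)C(C)(C)C)CCc1ccc(O[Si](C)(C)C(C)(C)C)cc1
F2 | step 9 | S-ethyl (3S,5R)-3-[3-acetyl-2-hydroxy-4-methoxy-6-(TIPS-oxy)phenyl]-5-(TBS-oxy)-7-[4-(TBS-oxy)phenyl]heptanethioate | COc1cc(O[Si](C(C)C)(C(C)C)C(C)C)c(c(O)c1C(C)=O)[C@H](CC(=O)SCC)C[C@H](O[Si](C)(C)C(C)(C)C)CCc1ccc(O[Si](C)(C)C(C)(C)C)cc1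
F3 | step 9 | [4-(TBS-oxy)phenyl]zinc chloride | CC(C)(C)[Si](C)(C)Oc1ccc([Zn]Cl)cc1
F0 | step 11 | none | none
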